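**The pitfall.** Q looks like a second substrate, and the tempting step is to scale the loss of D with its charge, pseudo-first-order fashion. But D has another way out, pairing to E, which takes no Q.

| setting | teal | east | north | north-west |
|---|---|---|---|---|
| D | 20 mM | 20 mM | 20 mM | 20 mM |
| Q | 1.8 equiv | 1.20 equiv | 1.20 equiv | 1.20 equiv |
| Z | 1.2 equiv | 1.20 equiv | 1.60 equiv | 2.00 equiv |
| remark | run made earlier |  |  |  |
| time |  | 10 h | 10 h | 10 h |

teal run (percent of the D charged)

| time / h | D / % | J / % |
|---|---|---|
| 0.833 | 80.6 | 7.8 |
| 2.00 | 61.8 | 16.3 |
| 2.50 | 56.1 | 19.1 |
| 4.00 | 43.4 | 24.8 |

(standard deviation of a reading: 1 percentage point)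

- percent here means D units held: one E counts as two
- the earlier runs were read with a standard deviation of 1 percentage point
- reactions considered so far: D + Q -> L + J; Q + L <-> G; L + Z <-> X; 2 D -> E
- no earlier run changes the charge of Z; that part of a forecast is a guess

1. part of the D that has reacted at the end, east
2. part of the D that has reacted at the end, north
3. part of the D that has reacted at the end, north-west
4. what raising the equivalents of Z from its lowest to its highest value here does to the part of the D that has reacted (changes below 5 percentage points count as none) (no change / it rises / it falls)

**Reading teal.** By 4.00 h the teal flask has lost 56.6% of its D. J holds 24.8%, so the remaining 31.8% went to E, which makes 0.780 as a reading, with the scatter of 1 percentage point. The first step runs as D times Q and pairing as D squared, so this ratio follows Q over D. Scaling by the Q charges gives east 0.520 for the route ratio, a selectivity factor: the D taken by Q per D taken by pairing.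

**East against teal.** With the ratio held, both routes go as D squared, so the reciprocal of the fraction of D left, less one, grows evenly with time. Teal's 43.4% left then gives a pairing pace of 0.183 h⁻¹. East's total pace stands at 0.854 of teal's, higher than the 0.667 given by the ratio of the Q charges, because pairing takes no Q. Over 10 h this reckoning gives 73.6% reacted in east. Z stands in neither route, so the guess for north and north-west is the same figure.

**The forecast.** It gave 75.5%, 76.5% and 77%, each higher than the 73.6% reckoned here, trend no change, holding that “Most D loss is dimerisation, which doesn't involve Z”.

**The result.** The flasks give 75.0%, 75.0% and 75.1%, so the trend is no change, with a change of 0.075 points.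

    D + Q → L + J (k = 0.0526 M⁻¹ min⁻¹)
    Q + L ⇌ G, settled at all times (K = 19400 M⁻¹)
    L + Z ⇌ X (K = 8.45 × 10⁵ M⁻¹, k = 3.50 M⁻¹ min⁻¹)
    2 D → E (k = 0.0738 M⁻¹ min⁻¹)

**The rates.** In north the step from D and Q uses D at 0.43 of the pairing rate just after the start and 0.98 at 10.0 h, so at both moments it is the slower of the two steps. The reckoned route ratio of 0.520 stands above the first of these values and below the second.

**A second flask.** North with 8.0 mM of D keeps its equivalents, so the route ratio stays 0.520, while the pairing pace falls with D to 0.0733 h⁻¹. That reckons 52.7% reacted and 18.0% as J; the flask gives 52.1% and 17.6%.

The earlier runs and the new flask were computed for substances that don't exist; scatter was added.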